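Which way of charging the same L, J and Q leaves the most E, counted as a fraction of the L put in?

    L + J ⇌ Q + E (K1 = 5.2, k1 = 1.6 M⁻¹ h⁻¹)
    E + J ⇌ Q + Z (K2 = 95, k2 = 0.53 M⁻¹ h⁻¹)
    Q → D (k3 = 0.011 h⁻¹)

common to all: Q 80.0 mM

|  | L | J | time | remark |
|---|---|---|---|---|
| cedar | 16 mM | 19.2 mM | 20 d | a closed flask charged with all of it at once and left for 20 d |
| birch | 16 mM | 19.2 mM |  | one stirred flow tank at steady state, fed with the mixture as stated, mean residence time 20 d |
| oak | 16 mM (fed, over 10.0 d) | 19.2 mM | 20 d | all but L at the start; L goes in evenly over 10.0 d, the run ends at 20 d |
| maple | 16 mM | 19.2 mM (fed, over 10.0 d) | 20 d | all but J at the start; J goes in evenly over 10.0 d, the run ends at 20 d |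

- the stated concentrations are those of everything mixed, before any reaction; amounts are the same in each set-up
- the feed brings no volume worth counting
- run time (cedar): 20 d

- the set-up with the highest amount of E at the outlet or at the end, in percent of the L put in ("none" if the first two lie within 2 percentage points) (cedar / birch / oak / maple / none)
- amount of E at the outlet or at the end, in percent of the L put in, cedar
- amount of E at the outlet or at the end, in percent of the L put in, birch
- amount of E at the outlet or at the end, in percent of the L put in, oak
- amount of E at the outlet or at the end, in percent of the L put in, maple

Two numbers here seem to quarrel. At J as charged, step 2 alone gives E a forward half-life of 2.8 d, shorter than the run of 20 d, and that many half-lives would leave 0.756% of E. Yet J is charged at only 1.20 per L, which is less than the two J that full conversion to Z takes, so J is the limiting reagent for making Z.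

So count what is left, not what is made, in fractions of the L charge. L that has gone is E or Z, so E is the whole charge less L left less Z. Each L turned spends one J and each Z a second, and the way back returns them. Taking one balance from the other, you get E = B + J left − 2 × L left, where B is two less the J charged per L, the balance mark 80.0%. Neither Q nor D enters this balance, so it holds at the outlet of birch and, in cedar, oak and maple, once the whole charge is in; in oak and maple dosing ends at 10.0 d, before the end of the run.

The quarrel now clears: the forward half-life stretches as J falls. Suppose L all turned and no Z yet: then J left is 20.0% of the L charge, and the forward half-life at that J is 17.0 d, longer than the 2.8 d at J as charged. My reckoning stops here: I commit to E lying on that balance, so that at a given J left each point of L left costs 2 points of E. It doesn't rank the set-ups.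

The forecast, holding that “Feeding J slowly keeps J low while E builds”, gave 37.5% for cedar, 30% for birch, 40.5% for oak and 45.5% for maple, with maple best.

The simulation gives 36.9% for cedar, 29.9% for birch, 39.1% for oak and 43.9% for maple, so maple is highest. In maple, 34.1% of the L charge ended as Z, which leaves 22.1% as L, and then 80.0% less 2 times that is 35.8%, so J left is 8.10%. In cedar, L left at the end is 23.9%, so the same balance gives J left of 4.67% of the L charge, at which the forward half-life of E is about 73.0 d.

The constants are invented; the run is a simulation.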